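**Plan**
- Retrosynthetic cuts: C4a–C5 and C8–C8a of the 5,6,7,8-tetrahydrochromone half (both in one [4+2] step), then C6–O and C7–H, the ArO–CH2 bond of the diene precursor, and the C–C/C–O bonds that close the two pyranone rings.
- Enabling feature: O5 and O8 are cis and sit on the two carbons flanking the C4a=C8a bond shared with the pyranone ring. The carbocycle is therefore a diene adduct of the C2=C3 bond of a monocyclic 4-pyranone, with the C8 aryl ether arriving on the diene terminus.
- Forward order: the aromatic chromone 7 is made from paeonol, alkylated and converted into the (1E,3Z)-aryloxy-bis(silyloxy)diene 13. The sulfinylpyranone 19 is built separately. 13 and 19 close the carbocycle (step 11); O6, H7 and desilylation finish the route.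
- Stereochemistry: C5/C8 cis from the diene geometry, their absolute sense from the sulfinyl group; C6 from epoxidation anti to O5 and O8; C7 from hydride delivery by the C6 hydroxyl.

Key step: step 11

Assumption: the cycloaddition is run without a chelating Lewis acid, so the sulfinyl conformer with S–O syn to C2=C3 controls the face; with endo approach this calls for the (R)-sulfinylpyranone, which derives from (S)-methyl p-tolyl sulfoxide (same spatial arrangement at sulfur; the descriptor changes once the sulfur-bearing carbon outranks tolyl).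

Abbreviations: ArO = [7-methoxy-4-oxo-2-(2-phenylethyl)-4H-chromen-6-yl]oxy; TBS = tert-butyldimethylsilyl; TES = triethylsilyl. Chromone numbering (O1, C2–C4, C4a, C5–C8, C8a) is used for all bicyclic intermediates.

**Route**

Step 1
Reactants: 1 paeonol
Product: 3 1-(2,5-dihydroxy-4-methoxyphenyl)ethanone, via aryl potassium sulfate 2 (not isolated)
Conditions: K2S2O8, KOH, H2O, 15 °C; then conc. HCl, 90 °C
Reagents that add atoms: potassium peroxodisulfate, [K+].[K+].[O-]S(=O)(=O)OOS(=O)(=O)[O-]
Why: Elbs persulfate oxidation, in which the phenoxide is attacked by peroxodisulfate at the free position para to the phenolic oxygen (C5) and the aryl sulfate is then hydrolysed by acid.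

Step 2
Reactants: 3 1-(2,5-dihydroxy-4-methoxyphenyl)ethanone
Product: 4 1-[2-hydroxy-4-methoxy-5-(methoxymethoxy)phenyl]ethanone
Conditions: MeOCH2Cl (1.05 equiv), iPr2NEt, CH2Cl2, 0 °C → rt
Reagents that add atoms: chloromethyl methyl ether, COCCl
Why: O-alkylation (acetal-type ether formation) that should occur only at the 5-hydroxyl, because the 2-hydroxyl is held in a hydrogen bond to the acetyl carbonyl.

Step 3
Reactants: 4 1-[2-hydroxy-4-methoxy-5-(methoxymethoxy)phenyl]ethanone; 5 methyl 3-phenylpropanoate
Product: 7 6-hydroxy-7-methoxy-2-(2-phenylethyl)-4H-chromen-4-one, via diketone 6 (not isolated)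
Conditions: NaH, THF, reflux; then conc. HCl, MeOH, reflux
Reagents that add atoms: none
Why: crossed Claisen condensation of the ketone enolate with the ester gives the 1,3-diketone, and acid then effects cyclodehydration to the chromone and cleaves the methoxymethyl acetal in the same operation.

Step 4
Reactants: 8 4,4-dimethoxybutan-2-one
Product: 9 1-bromo-4,4-dimethoxybutan-2-one
Conditions: Br2, MeOH, 0 °C → rt
Reagents that add atoms: bromine, BrBr
Why: acid-catalysed α-bromination of a methyl ketone in methanol, which should take place at the methyl group while the dimethyl acetal is preserved by the solvent.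

Step 5
Reactants: 7 6-hydroxy-7-methoxy-2-(2-phenylethyl)-4H-chromen-4-one; 9 1-bromo-4,4-dimethoxybutan-2-one
Product: 10 1-ArO-4,4-dimethoxybutan-2-one
Conditions: K2CO3, acetone, rt
Reagents that add atoms: none
Why: Williamson ether synthesis, SN2 displacement of the α-bromo ketone by the phenoxide.

Step 6
Reactants: 10 1-ArO-4,4-dimethoxybutan-2-one
Product: 12 (E)-1-ArO-4-(tert-butyldimethylsilyloxy)but-3-en-2-one, via keto aldehyde 11 (not isolated)
Conditions: 1 M HCl, THF, rt; then tBuMe2SiCl, Et3N, CH2Cl2, 0 °C
Reagents that add atoms: water, O; tert-butyldimethylsilyl chloride, CC(C)(C)[Si](C)(C)Cl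
Why: acetal hydrolysis unmasks the β-keto aldehyde, whose hydroxymethylene enol is O-silylated at the aldehyde-derived oxygen to the more stable (E) vinylogous silyl ester.

Step 7
Reactants: 12 (E)-1-ArO-4-(tert-butyldimethylsilyloxy)but-3-en-2-one
Product: 13 (1E,3Z)-4-ArO-1-(tert-butyldimethylsilyloxy)-3-(triethylsilyloxy)buta-1,3-diene
Conditions: Et3SiOTf (1.2 equiv), Et3N, Et2O, −78 → 0 °C; non-aqueous work-up, used at once
Reagents that add atoms: triethylsilyl trifluoromethanesulfonate, CC[Si](CC)(CC)OS(=O)(=O)C(F)(F)F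
Why: soft enolisation (silyl triflate and amine) of the only enolisable position, ArOCH2, should give the silyl enol ether with OAr cis to OSi (3Z), as in the established preparation of 4-alkoxy- and 4-acyloxy-1-oxy-3-silyloxybutadienes from α-oxygenated enones.

Step 8
Reactants: 14 (S)-methyl p-tolyl sulfoxide
Product: 15 (S)-1-(p-tolylsulfinyl)propan-2-one
Conditions: LiN(iPr)2 (2.2 equiv), THF, −78 °C; EtOAc; aq. NH4Cl
Reagents that add atoms: ethyl acetate, CCOC(C)=O
Why: Claisen-type acylation of the α-sulfinyl carbanion by the ester, the second equivalent of base protecting the product as its enolate; the sulfur stereocentre is not touched.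

Step 9
Reactants: 15 (S)-1-(p-tolylsulfinyl)propan-2-one
Product: 16 (R)-4-(dimethylamino)-3-(p-tolylsulfinyl)but-3-en-2-one
Conditions: Me2NCH(OMe)2, PhMe, 50 °C
Reagents that add atoms: N,N-dimethylformamide dimethyl acetal, COC(OC)N(C)C
Why: aminomethylenation of the active methylene between sulfinyl and carbonyl groups by the formamide acetal; the sulfur configuration is carried through unchanged in space.

Step 10
Reactants: 16 (R)-4-(dimethylamino)-3-(p-tolylsulfinyl)but-3-en-2-one; 17 3-phenylpropanoyl chloride
Product: 19 (R)-6-(2-phenylethyl)-3-(p-tolylsulfinyl)-4H-pyran-4-one, via diketo enaminone 18 (not isolated)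
Conditions: LiN(SiMe3)2 (2.2 equiv), THF, −78 °C; 17; then CF3CO2H, CH2Cl2, rt
Reagents that add atoms: none
Why: 4-pyranone synthesis from a vinylogous amide, C-acylation of its methyl ketone enolate followed by acid-induced 6-endo addition–elimination of the diketone enol oxygen at the enamine carbon with loss of dimethylamine; a halide-free acid is used so that the sulfoxide does not racemise.

Step 11
Reactants: 13 (1E,3Z)-4-ArO-1-(tert-butyldimethylsilyloxy)-3-(triethylsilyloxy)buta-1,3-diene; 19 (R)-6-(2-phenylethyl)-3-(p-tolylsulfinyl)-4H-pyran-4-one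
Product: 21 (5R,8R)-8-ArO-5-(tert-butyldimethylsilyloxy)-2-(2-phenylethyl)-7-(triethylsilyloxy)-5,8-dihydro-4H-chromen-4-one, via sulfinyl cycloadduct 20 (not isolated)
Conditions: 13 (1.5 equiv), PhMe, 4 Å molecular sieves, 25 → 60 °C; product used at once
Reagents that add atoms: none
Why: Proposed new method: the electron-rich diene 13 should add thermally to the C2=C3 bond of 19, which carries ketone and sulfinyl groups on the same carbon, in a normal-electron-demand Diels–Alder reaction, and the endo adduct 20 should then lose 4-methylbenzenesulfenic acid by syn elimination (C4a–S, C8a–H) to return the 4-pyranone. The closest known reaction type is the cycloaddition–sulfoxide elimination of enantiopure 2-(p-tolylsulfinyl)quinones and 2-sulfinyl enones with oxygenated dienes; a 3-sulfinyl-4-pyranone has not been used as the dienophile. The carbocycle closes by the intermolecular [4+2] annulation itself, C8–C8a forming between the nucleophilic aryloxy-bearing diene terminus and the β-carbon of the enone and C4a–C5 between the silyloxy-bearing terminus and the α-carbon, so matched polarity fixes the regiochemistry. C5 and C8 come out cis because both oxygens are outward substituents of the (1E,3Z)-diene and the addition is suprafacial; their absolute configuration (5R,8R) follows from endo approach to the C3-Re face of 19, the face that carries the sulfur lone pair and is remote from the tolyl group when S–O lies syn to C2=C3 in the non-chelated (R)-sulfoxide. Besides regio-, endo- and face selectivity the step needs elimination toward C8a and not C5: H8a is held syn to sulfur by the cis ring fusion and its loss gives the conjugated pyranone. No Lewis acid is added (chelation of S–O and C4=O would expose the other face) and the temperature is kept at or below 60 °C so that 21 does not aromatise by 1,4-loss of silanol or phenol.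

Step 12
Reactants: 21 (5R,8R)-8-ArO-5-(tert-butyldimethylsilyloxy)-2-(2-phenylethyl)-7-(triethylsilyloxy)-5,8-dihydro-4H-chromen-4-one
Product: 23 (5S,6R,8R)-8-ArO-5-(tert-butyldimethylsilyloxy)-6-hydroxy-2-(2-phenylethyl)-5,6-dihydro-4H-chromene-4,7(8H)-dione, via silyloxy epoxide 22 (not isolated)
Conditions: dimethyldioxirane (1.1 equiv), acetone/CH2Cl2, −78 °C; then AcOH, THF/H2O, 0 °C; crude product taken on directly
Reagents that add atoms: dimethyldioxirane, CC1(C)OO1
Why: Rubottom oxidation, in which the silyl enol ether is epoxidised from the face opposite the two flanking oxygens (O5 and O8 are on the same face), which sets O6 trans to O5, and the silyloxy epoxide is hydrolysed to the α-hydroxy ketone.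

Step 13
Reactants: 23 (5S,6R,8R)-8-ArO-5-(tert-butyldimethylsilyloxy)-6-hydroxy-2-(2-phenylethyl)-5,6-dihydro-4H-chromene-4,7(8H)-dione
Product: 24 (5S,6S,7S,8S)-8-ArO-5-(tert-butyldimethylsilyloxy)-6,7-dihydroxy-2-(2-phenylethyl)-5,6,7,8-tetrahydro-4H-chromen-4-one
Conditions: Me4NBH(OAc)3, MeCN/AcOH, −30 °C
Reagents that add atoms: none
Why: Evans–Saksena hydroxyl-directed reduction, in which the C6 hydroxyl exchanges onto boron and delivers hydride to C7 from its own face, giving the 6,7-trans diol and hence O7 cis to the aryl ether; the vinylogous ester carbonyls should not react and the acidic medium avoids enolisation toward C8.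

Step 14
Reactants: 24 (5S,6S,7S,8S)-8-ArO-5-(tert-butyldimethylsilyloxy)-6,7-dihydroxy-2-(2-phenylethyl)-5,6,7,8-tetrahydro-4H-chromen-4-one
Product: 25 (5S,6R,7S,8S)-8-ArO-5,6,7-trihydroxy-2-(2-phenylethyl)-5,6,7,8-tetrahydro-4H-chromen-4-one (CNP0125425.2)
Conditions: HF·pyridine, pyridine, THF, 0 °C → rt
Reagents that add atoms: none
Why: fluoride-mediated cleavage of the silyl ether under buffered, non-basic conditions, which should leave the C5 and C8 C–O bonds and all four stereocentres untouched.

**Compound list**

1 | paeonol, 1-(2-hydroxy-4-methoxyphenyl)ethanone | CC(=O)c1ccc(OC)cc1O | starting material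
2 | potassium 5-acetyl-4-hydroxy-2-methoxyphenyl sulfate | CC(=O)c1cc(OS(=O)(=O)[O-])c(OC)cc1O.[K+] | intermediate
3 | 1-(2,5-dihydroxy-4-methoxyphenyl)ethanone | CC(=O)c1cc(O)c(OC)cc1O | intermediate
4 | 1-[2-hydroxy-4-methoxy-5-(methoxymethoxy)phenyl]ethanone | CC(=O)c1cc(OCOC)c(OC)cc1O | intermediate
5 | methyl 3-phenylpropanoate | COC(=O)CCc1ccccc1 | starting material
6 | 1-[2-hydroxy-4-methoxy-5-(methoxymethoxy)phenyl]-5-phenylpentane-1,3-dione | O=C(CC(=O)CCc1ccccc1)c1cc(OCOC)c(OC)cc1O | intermediate
7 | 6-hydroxy-7-methoxy-2-(2-phenylethyl)-4H-chromen-4-one | COc1cc2oc(CCc3ccccc3)cc(=O)c2cc1O | intermediate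
8 | 4,4-dimethoxybutan-2-one | CC(=O)CC(OC)OC | starting material
9 | 1-bromo-4,4-dimethoxybutan-2-one | BrCC(=O)CC(OC)OC | intermediate
10 | 1-ArO-4,4-dimethoxybutan-2-one | COc1cc2oc(CCc3ccccc3)cc(=O)c2cc1OCC(=O)CC(OC)OC | intermediate
11 | 4-ArO-3-oxobutanal (present mainly as its hydroxymethylene enol) | COc1cc2oc(CCc3ccccc3)cc(=O)c2cc1OCC(=O)CC=O | intermediate
12 | (E)-1-ArO-4-(tert-butyldimethylsilyloxy)but-3-en-2-one | COc1cc2oc(CCc3ccccc3)cc(=O)c2cc1OCC(=O)/C=C/O[Si](C)(C)C(C)(C)C | intermediate
13 | (1E,3Z)-4-ArO-1-(tert-butyldimethylsilyloxy)-3-(triethylsilyloxy)buta-1,3-diene | CC(C)(C)[Si](C)(C)O/C=C/C(O[Si](CC)(CC)CC)=C/Oc1cc2c(cc1OC)oc(CCc1ccccc1)cc2=O | intermediate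
14 | (S)-methyl p-tolyl sulfoxide | Cc1ccc(cc1)[S@](C)=O | starting material
15 | (S)-1-(p-tolylsulfinyl)propan-2-one | Cc1ccc(cc1)[S@](CC(C)=O)=O | intermediate
16 | (R)-4-(dimethylamino)-3-(p-tolylsulfinyl)but-3-en-2-one (push–pull C=C, geometry not fixed) | Cc1ccc(cc1)[S@](C(=CN(C)C)C(C)=O)=O | intermediate
17 | 3-phenylpropanoyl chloride | O=C(Cl)CCc1ccccc1 | starting material
18 | (R)-1-(dimethylamino)-7-phenyl-2-(p-tolylsulfinyl)hept-1-ene-3,5-dione | Cc1ccc(cc1)[S@](C(=CN(C)C)C(=O)CC(=O)CCc1ccccc1)=O | intermediate
19 | (R)-6-(2-phenylethyl)-3-(p-tolylsulfinyl)-4H-pyran-4-one | Cc1ccc(cc1)[S@@](=O)c1coc(CCc2ccccc2)cc1=O | intermediate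
20 | (4aR,5R,8R,8aS)-8-ArO-5-(tert-butyldimethylsilyloxy)-2-(2-phenylethyl)-4a-[(R)-p-tolylsulfinyl]-7-(triethylsilyloxy)-4a,5,8,8a-tetrahydro-4H-chromen-4-one (cis-fused endo adduct; O5, O8, C4 and O1 on one face, sulfur and H8a on the other) | COc1cc2oc(CCc3ccccc3)cc(=O)c2cc1O[C@@H]1[C@@H]2OC(CCc3ccccc3)=CC(=O)[C@]2([S@](=O)c2ccc(C)cc2)[C@H](O[Si](C)(C)C(C)(C)C)C=C1O[Si](CC)(CC)CC | intermediate
21 | (5R,8R)-8-ArO-5-(tert-butyldimethylsilyloxy)-2-(2-phenylethyl)-7-(triethylsilyloxy)-5,8-dihydro-4H-chromen-4-one (O5 and O8 cis) | COc1cc2oc(CCc3ccccc3)cc(=O)c2cc1O[C@@H]1c2oc(CCc3ccccc3)cc(=O)c2[C@H](O[Si](C)(C)C(C)(C)C)C=C1O[Si](CC)(CC)CC | intermediate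
22 | 6,7-epoxide of 21 on the face opposite O5 and O8, C7 still bearing the triethylsilyloxy group | COc1cc2oc(CCc3ccccc3)cc(=O)c2cc1O[C@@H]1c2oc(CCc3ccccc3)cc(=O)c2[C@H](O[Si](C)(C)C(C)(C)C)[C@H]3O[C@@]13O[Si](CC)(CC)CC | intermediate
23 | (5S,6R,8R)-8-ArO-5-(tert-butyldimethylsilyloxy)-6-hydroxy-2-(2-phenylethyl)-5,6-dihydro-4H-chromene-4,7(8H)-dione (O6 trans to O5) | COc1cc2oc(CCc3ccccc3)cc(=O)c2cc1O[C@@H]1c2oc(CCc3ccccc3)cc(=O)c2[C@H](O[Si](C)(C)C(C)(C)C)[C@@H](O)C1=O | intermediate
24 | (5S,6S,7S,8S)-8-ArO-5-(tert-butyldimethylsilyloxy)-6,7-dihydroxy-2-(2-phenylethyl)-5,6,7,8-tetrahydro-4H-chromen-4-one (O7 trans to O6, cis to O8) | COc1cc2oc(CCc3ccccc3)cc(=O)c2cc1O[C@@H]1c2oc(CCc3ccccc3)cc(=O)c2[C@H](O[Si](C)(C)C(C)(C)C)[C@@H](O)[C@@H]1O | intermediate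
25 | (5S,6R,7S,8S)-8-ArO-5,6,7-trihydroxy-2-(2-phenylethyl)-5,6,7,8-tetrahydro-4H-chromen-4-one, CNP0125425.2 | COc1cc2oc(CCc3ccccc3)cc(=O)c2cc1O[C@@H]1c2oc(CCc3ccccc3)cc(=O)c2[C@H](O)[C@@H](O)[C@@H]1O | target

**Step count**

Total: 14 steps. Longest linear sequence: 10 steps (1 → 25 through steps 1, 2, 3, 5, 6, 7, 11, 12, 13, 14). Step 4 and steps 8–10 are side branches.

**Steps most likely to fail, with fallbacks**

Step 11. What may go wrong: the vinylogous-ester double bond may be too poor a dienophile below the temperature at which the product aromatises; the sulfenic acid may be lost toward C5 instead of C8a; face selection by the sulfoxide may be weak. The fallback sets out from diene 13 and acid chloride 17 and returns at 21, using a dienophile class that is known to accept silyloxy dienes and a separate, known step to restore the pyranone. Commercial allyl acetoacetate is condensed with Me2NCH(OMe)2 to allyl 2-[(dimethylamino)methylidene]-3-oxobutanoate F1. Its methyl ketone enolate (LiN(SiMe3)2, THF, −78 °C) is acylated with 17 to allyl 2-[(dimethylamino)methylidene]-3,5-dioxo-7-phenylheptanoate F2, which is closed with CF3CO2H to allyl 4-oxo-6-(2-phenylethyl)-4H-pyran-3-carboxylate F3. This 3-alkoxycarbonyl-4-pyranone would be combined with 13 in the presence of Cu(OTf)2 and a tert-butyl-bis(oxazoline) ligand; divalent copper is bound by both carbonyl groups of the β-keto ester, and the ligand antipode is chosen for the 5R,8R series. The cis-fused Diels–Alder adduct with an angular allyl ester F4 should result. Pd(OAc)2/PPh3 in MeCN at 80 °C then brings about Tsuji decarboxylation–dehydrogenation of the allyl β-keto ester (zerovalent palladium formed in the flask, loss of CO2, palladium enolate, β-hydride elimination of H8a), which re-forms C4a=C8a and gives 21.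

Step 12. What may go wrong: aromatisation of the dihydrochromone by 1,4-elimination during epoxidation or on the acidic hydrolysis, and enolisation followed by elimination once the C7 ketone is present. The fallback sets out from 21 and returns at 25 without a C7 ketone ever being formed. Hydroboration with BH3·SMe2 (THF, −20 °C) should add boron to C6 and hydrogen to C7 from the face opposite O5 and O8, giving the C6 alkylborane F5. Oxidation with NaBO3·4H2O (retention at carbon) gives the 6-hydroxy-7-(triethylsilyloxy) analogue of 24, F6, in which C6 and C7 are both set by the one syn addition. HF·pyridine, as in step 14, then removes both silyl groups and gives 25.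

Step 13. What may go wrong: hydride delivery from the wrong face if ligand exchange at boron is slow, or epimerisation at C8 and elimination of the sensitive α-hydroxy ketone in the reaction medium. The fallback sets out from 23 and returns at 24 and replaces substrate-directed hydride delivery by catalyst control under neutral conditions: reduction with an NADPH-dependent ketoreductase (isopropanol as the terminal reductant, phosphate buffer pH 7 with DMSO as cosolvent, 25 °C), the enzyme being selected from a screening panel for the 7S alcohol.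

**Further compounds**

F1 | step 11 | allyl 2-[(dimethylamino)methylidene]-3-oxobutanoate | C=CCOC(=O)C(=CN(C)C)C(C)=O
F2 | step 11 | allyl 2-[(dimethylamino)methylidene]-3,5-dioxo-7-phenylheptanoate | C=CCOC(=O)C(=CN(C)C)C(=O)CC(=O)CCc1ccccc1
F3 | step 11 | allyl 4-oxo-6-(2-phenylethyl)-4H-pyran-3-carboxylate | C=CCOC(=O)c1coc(CCc2ccccc2)cc1=O
F4 | step 11 | allyl ester analogue of 20: cis-fused 4a-(allyloxycarbonyl)-8-ArO-5-(tert-butyldimethylsilyloxy)-2-(2-phenylethyl)-7-(triethylsilyloxy)-4a,5,8,8a-tetrahydro-4H-chromen-4-one | COc1cc2oc(CCc3ccccc3)cc(=O)c2cc1O[C@@H]1[C@@H]2OC(CCc3ccccc3)=CC(=O)[C@]2(C(=O)OCC=C)[C@H](O[Si](C)(C)C(C)(C)C)C=C1O[Si](CC)(CC)CC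
F5 | step 12 | 6-boranyl-8-ArO-5-(tert-butyldimethylsilyloxy)-2-(2-phenylethyl)-7-(triethylsilyloxy)-5,6,7,8-tetrahydro-4H-chromen-4-one (boron trans to O5 and to O7) | COc1cc2oc(CCc3ccccc3)cc(=O)c2cc1O[C@@H]1c2oc(CCc3ccccc3)cc(=O)c2[C@H](O[Si](C)(C)C(C)(C)C)[C@@H](B)[C@@H]1O[Si](CC)(CC)CC
F6 | step 12 | 8-ArO-5-(tert-butyldimethylsilyloxy)-6-hydroxy-2-(2-phenylethyl)-7-(triethylsilyloxy)-5,6,7,8-tetrahydro-4H-chromen-4-one (configuration as in 24) | COc1cc2oc(CCc3ccccc3)cc(=O)c2cc1O[C@@H]1c2oc(CCc3ccccc3)cc(=O)c2[C@H](O[Si](C)(C)C(C)(C)C)[C@@H](O)[C@@H]1O[Si](CC)(CC)CC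
F0 | step 13 | none | none
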